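**Strategy.** The route rests on ring A (C1, C10, C11, C12, C13, C14; briarane numbering). On this ring the C12 oxygen and the C2 carbon are cis, while C9 and the C11 methyl lie together on the other face. A Diels–Alder reaction of 3-methyl-2H-pyran-2-one with (Z)-but-2-enoic acid exploits this pattern: the lactone bridge of the pyrone becomes O12 and C2, the endo cis-dienophile delivers C10 and C11, and the C1–C10 and C11–C12 bonds form together with four contiguous stereocentres. The bridged lactone is then opened at C2, the butanolide is built on C9, and ring-closing metathesis at C5=C6 closes the ten-membered ring.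

Key step: step 3

Remark: atoms are numbered as in the briarane skeleton (C1–C14 ring carbons, C15 methyl on C1, C16 methyl on C5, C17–C19 lactone carbons, C18 methyl on C17, C20 methyl on C11). The cycloaddition gives a racemate, so 5, 8 and 9 are racemic (their SMILES show the enantiomer that is carried on); the absolute configuration is introduced in step 6.

Step 1
Reactants: 1 3-bromo-2H-pyran-2-one
Product: 2 3-methyl-2H-pyran-2-one
Conditions: MeZnCl, Pd(PPh3)4 (cat.), THF, 50 °C
Reagents that add atoms: methylzinc chloride, C[Zn]Cl
Why: Negishi cross-coupling (oxidative addition of the C3–Br bond to zerovalent palladium, transmetalation from zinc, reductive elimination) installs the future C15 methyl under non-basic conditions that leave the pyranone ring intact.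

Step 2
Reactants: 3 but-2-ynoic acid
Product: 4 (Z)-but-2-enoic acid
Conditions: H2 (1 atm), Pd/CaCO3 poisoned with Pb(OAc)2 (Lindlar catalyst), quinoline, EtOAc, rt
Reagents that add atoms: none
Why: Lindlar semi-hydrogenation adds H2 syn to the alkyne and stops at the alkene, which fixes the Z geometry that later places C9 and the C11 methyl cis.

Step 3
Reactants: 2 3-methyl-2H-pyran-2-one; 4 (Z)-but-2-enoic acid
Product: 5 rac-(1R*,4S*,7R*,8S*)-4,7-dimethyl-3-oxo-2-oxabicyclo[2.2.2]oct-5-ene-8-carboxylic acid
Conditions: CH2Cl2, 13 kbar, 40 °C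
Reagents that add atoms: none
Why: Concerted, suprafacial [4+2] cycloaddition in which C3 and C6 of pyrone 2 (the future C1 and C12) bond to the α- and β-carbons of acid 4 (the future C10 and C11); the closest known reaction type is the Diels–Alder reaction of 2-pyrones with acrylic dienophiles, which gives isolable bridged lactones when run under pressure below the temperature of CO2 loss. Ring A closes as the six-membered ring of this intermolecular cycloaddition and is bridged by the lactone that the pyrone already holds, so the C2 carbonyl and O12 must end cis on ring A. C1 and C12 are fixed by that bridge, C10 and C11 are cis to each other because the Z geometry of 4 is retained, and both the carboxyl and the methyl point towards the C13=C14 bridge through the endo transition state (secondary overlap of the carboxyl with the diene, favoured further by pressure). The step needs the regiochemistry pyrone C3 to the carboxyl-bearing carbon and endo selectivity: the first is the usual preference of 2-pyrones with acceptor-substituted alkenes and is reinforced by the 3-methyl donor, the second rests on the Alder rule. The adduct is racemic.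

Step 4
Reactants: 5 racemic bicyclic lactone acid; 6 2-(2-bromoethyl)-2-methyl-1,3-dioxolane
Product: 8 rac-(1S*,2S*,5R*,6R*)-5-hydroxy-2,6-dimethyl-2-[3-(2-methyl-1,3-dioxolan-2-yl)propanoyl]cyclohex-3-ene-1-carboxylic acid, via Grignard reagent 7 (not isolated)
Conditions: 6, Mg, THF, 25 °C; then 5, THF, −78 → −20 °C; 1 M HCl to pH 3, 0 °C
Reagents that add atoms: none
Why: Acyl substitution of the strained bridged lactone by the Grignard reagent, in which the first equivalent only deprotonates the acid (the carboxylate is inert), the second adds to the lactone carbonyl (C2), and the hindered magnesium hemiketal next to quaternary C1 resists a second addition at low temperature; O12 is released as the alcohol and no stereocentre changes.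

Step 5
Reactants: 8 racemic keto hydroxy acid
Product: 9 rac-S-ethyl (1S*,2S*,5R*,6R*)-5-hydroxy-2,6-dimethyl-2-[3-(2-methyl-1,3-dioxolan-2-yl)propanoyl]cyclohex-3-ene-1-carbothioate
Conditions: EtSH, EDC·HCl, DMAP (cat.), CH2Cl2, 0 °C → rt
Reagents that add atoms: ethanethiol, CCS
Why: Steglich-type thioesterification through the O-acylisourea and the acylpyridinium ion, in which the thiol outcompetes the hindered secondary C12 hydroxyl; the thioester masks the acid for step 6 and prepares the aldehyde of step 8.

Step 6
Reactants: 9 racemic keto thioester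
Product: 10 S-ethyl (1S,2S,5R,6R)-5-hydroxy-2-[(1R)-1-hydroxy-4-(2-methyl-1,3-dioxolan-2-yl)butyl]-2,6-dimethylcyclohex-3-ene-1-carbothioate
Conditions: (S)-2-methyl-CBS-oxazaborolidine (0.2 equiv), catecholborane, toluene, −78 → −40 °C; chromatographic removal of the diastereomer
Reagents that add atoms: none
Why: Corey–Bakshi–Shibata reduction in which the oxazaborolidine binds the ketone with the tert-alkyl side (C1) away from the catalyst and should deliver hydride to the same carbonyl face in both enantiomers of 9 (reagent control, as for tert-alkyl methyl ketones), so that the racemate becomes two (2R)-configured diastereomers and chromatography leaves 10 as a single enantiomer; catecholborane spares thioester, ketal and alkene.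

Step 7
Reactants: 10 diol thioester
Product: 11 S-ethyl (1S,2S,5R,6R)-5-acetoxy-2-[(1R)-1-acetoxy-4-(2-methyl-1,3-dioxolan-2-yl)butyl]-2,6-dimethylcyclohex-3-ene-1-carbothioate
Conditions: Ac2O, pyridine, DMAP (cat.), CH2Cl2, rt
Reagents that add atoms: acetic anhydride, CC(=O)OC(C)=O
Why: DMAP-catalysed acylation of the C2 and C12 hydroxyls installs both acetates of the target before the C9 hydroxyl exists, so no later differentiation of hydroxyls is needed.

Step 8
Reactants: 11 diacetate thioester
Product: 12 (1S,2S,5R,6R)-5-acetoxy-2-[(1R)-1-acetoxy-4-(2-methyl-1,3-dioxolan-2-yl)butyl]-2,6-dimethylcyclohex-3-ene-1-carbaldehyde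
Conditions: Et3SiH, Pd/C (cat.), acetone, rt
Reagents that add atoms: none
Why: Fukuyama reduction (oxidative addition of the thioester C–S bond to palladium, hydride transfer from the silane, reductive elimination) gives the C9 aldehyde under neutral conditions that spare the acetates, the ketal and the epimerizable C10.

Step 9
Reactants: 13 2,2-diethoxyacetaldehyde
Product: 14 1,1-dibromo-3,3-diethoxyprop-1-ene
Conditions: CBr4, PPh3, Et3N, CH2Cl2, 0 °C
Reagents that add atoms: carbon tetrabromide, BrC(Br)(Br)Br
Why: Corey–Fuchs (Ramirez) dibromo-olefination of the aldehyde by the ylide Ph3P=CBr2, with triethylamine protecting the acetal from acid.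

Step 10
Reactants: 14 1,1-dibromo-3,3-diethoxyprop-1-ene; 15 methyl 2-bromopropanoate
Product: 17 methyl (3Z)-3-bromo-5,5-diethoxy-2-methylpent-3-enoate, via Reformatsky reagent 16 (not isolated)
Conditions: 15, Zn, THF, 40 °C; then 14, Pd[P(t-Bu)3]2 (cat.), THF, rt
Reagents that add atoms: none
Why: Negishi-type coupling of the zinc ester enolate with the 1,1-dibromoalkene, in which palladium inserts selectively into the less hindered C–Br bond trans to the acetal substituent, so the ester branch ends trans to C6 and the remaining bromine cis to it (Z); the ester α-carbon (C17) forms as a mixture that is equilibrated in step 12.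

Step 11
Reactants: 12 aldehyde; 17 methyl (3Z)-3-bromo-5,5-diethoxy-2-methylpent-3-enoate
Product: 18 C9 triethylsilyl ether of the (9R)-allylic alcohol formed by joining C9 of 12 to C8 of 17 (Z-alkene C7=C8 retained, epimers at C17)
Conditions: CrCl2 (15 mol%), NiCl2 (2 mol%), Mn, Et3SiCl, DMF/DME, 50 °C
Reagents that add atoms: chlorotriethylsilane, CC[Si](Cl)(CC)CC
Why: Nozaki–Hiyama–Kishi reaction catalytic in chromium (nickel inserts into the alkenyl bromide with retention of geometry, transmetalation to chromium, addition to the aldehyde, silyl chloride releases chromium from the alkoxide and Mn regenerates CrCl2), in which Felkin–Anh addition anti to quaternary C1 with the C11 branch as medium group should give the (9R)-carbinol, trapped as its silyl ether so that it cannot lactonize onto the ester.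

Step 12
Reactants: 18 silyl ether
Product: 20 β-hydroxy-γ-lactone (O7–C19 lactone with 8-OH and 17-methyl; 9-OSiEt3; C6 diethyl acetal; C5 dioxolane; stereocentres as in 23), via diol ester 19 (not isolated)
Conditions: OsO4 (2 mol%), (DHQ)2PHAL (5 mol%), NMO, acetone/H2O, 0 °C; then DBU, toluene, 60 °C
Reagents that add atoms: 4-methylmorpholine N-oxide, C[N+]1([O-])CCOCC1; water, O
Why: Ligand-accelerated osmylation should pick the trisubstituted C7=C8 alkene over the hindered cis-disubstituted C13=C14 alkene and add both oxygens syn, on the face anti to the C9 silyloxy group in the conformer whose allylic C–H eclipses the alkene (the usual empirical preference of allylic ethers, matched by the face selection of the (DHQ)2PHAL ligand), which sets C7 and C8; the C7 hydroxyl then closes the γ-lactone on the methyl ester and DBU equilibrates C17 to the epimer with the methyl trans to the bulky C9 substituent.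

Step 13
Reactants: 20 lactone
Product: 21 keto aldehyde diol (C6 aldehyde, C5 methyl ketone, free 8-OH and 9-OH; stereocentres as in 23)
Conditions: 1 M HCl/THF (1:3), rt
Reagents that add atoms: water, O
Why: Acid hydrolysis converts the diethyl acetal into the C6 aldehyde and the dioxolane into the C5 methyl ketone and cleaves the silyl ether while acetates and lactone survive; the free C9 hydroxyl cannot form a lactol with C6 because that ring would be trans-fused to the lactone.

Step 14
Reactants: 21 keto aldehyde
Product: 22 diene (C6 vinyl group on C7 and C5 isopropenyl group; stereocentres as in 23)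
Conditions: Zn, CH2Br2, TiCl4, THF/CH2Cl2, 0 °C → rt
Reagents that add atoms: dibromomethane, BrCBr
Why: Takai–Lombardo methylenation with the non-basic zinc/titanium methylene reagent converts aldehyde and ketone into terminal alkenes without epimerizing C7 and without attacking lactone, acetates or free hydroxyls.

Step 15
Reactants: 22 diene
Product: 23 target, (1S,2R,5Z,7S,8R,9R,10S,11R,12R,17R)-2,12-diacetoxy-8,9-dihydroxybriara-5,13-dien-19,7-olide (CNP0286823.1)
Conditions: second-generation Hoveyda–Grubbs catalyst (15 mol%), 1,4-benzoquinone, toluene (1 mM), 90 °C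
Reagents that add atoms: none
Why: Ring-closing metathesis between the C6 vinyl and the C5 isopropenyl groups at high dilution closes the ten-membered ring with loss of ethene, and a ring of this size should hold the trisubstituted alkene as the Z isomer (C4 and C7 cis) required by the target.

**Compound list**

1 | 3-bromo-2H-pyran-2-one | O=C1OC=CC=C1Br | starting material
2 | 3-methyl-2H-pyran-2-one | CC1=CC=COC1=O | intermediate
3 | but-2-ynoic acid | CC#CC(=O)O | starting material
4 | (Z)-but-2-enoic acid | C/C=C\C(=O)O | intermediate
5 | rac-(1R*,4S*,7R*,8S*)-4,7-dimethyl-3-oxo-2-oxabicyclo[2.2.2]oct-5-ene-8-carboxylic acid (7-methyl and 8-carboxyl cis and syn to the C5=C6 bridge) | O=C1O[C@@H]2C=C[C@@]1(C)[C@H]([C@H]2C)C(=O)O | intermediate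
6 | 2-(2-bromoethyl)-2-methyl-1,3-dioxolane | CC1(CCBr)OCCO1 | starting material
7 | [2-(2-methyl-1,3-dioxolan-2-yl)ethyl]magnesium bromide (Grignard reagent) | CC1(CC[Mg]Br)OCCO1 | intermediate
8 | rac-(1S*,2S*,5R*,6R*)-5-hydroxy-2,6-dimethyl-2-[3-(2-methyl-1,3-dioxolan-2-yl)propanoyl]cyclohex-3-ene-1-carboxylic acid | O[C@@H]1C=C[C@@](C(=O)CCC2(C)OCCO2)(C)[C@H]([C@H]1C)C(=O)O | intermediate
9 | rac-S-ethyl (1S*,2S*,5R*,6R*)-5-hydroxy-2,6-dimethyl-2-[3-(2-methyl-1,3-dioxolan-2-yl)propanoyl]cyclohex-3-ene-1-carbothioate | O[C@@H]1C=C[C@@](C(=O)CCC2(C)OCCO2)(C)[C@H]([C@H]1C)C(=O)SCC | intermediate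
10 | S-ethyl (1S,2S,5R,6R)-5-hydroxy-2-[(1R)-1-hydroxy-4-(2-methyl-1,3-dioxolan-2-yl)butyl]-2,6-dimethylcyclohex-3-ene-1-carbothioate | O[C@@H]1C=C[C@@]([C@H](O)CCC2(C)OCCO2)(C)[C@H]([C@H]1C)C(=O)SCC | intermediate
11 | S-ethyl (1S,2S,5R,6R)-5-acetoxy-2-[(1R)-1-acetoxy-4-(2-methyl-1,3-dioxolan-2-yl)butyl]-2,6-dimethylcyclohex-3-ene-1-carbothioate | CC(=O)O[C@@H]1C=C[C@@]([C@H](OC(C)=O)CCC2(C)OCCO2)(C)[C@H]([C@H]1C)C(=O)SCC | intermediate
12 | (1S,2S,5R,6R)-5-acetoxy-2-[(1R)-1-acetoxy-4-(2-methyl-1,3-dioxolan-2-yl)butyl]-2,6-dimethylcyclohex-3-ene-1-carbaldehyde | CC(=O)O[C@@H]1C=C[C@@]([C@H](OC(C)=O)CCC2(C)OCCO2)(C)[C@H]([C@H]1C)C=O | intermediate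
13 | 2,2-diethoxyacetaldehyde | CCOC(C=O)OCC | starting material
14 | 1,1-dibromo-3,3-diethoxyprop-1-ene | CCOC(C=C(Br)Br)OCC | intermediate
15 | methyl 2-bromopropanoate | COC(=O)C(C)Br | starting material
16 | bromo(1-methoxy-1-oxopropan-2-yl)zinc (Reformatsky reagent) | COC(=O)C(C)[Zn]Br | intermediate
17 | methyl (3Z)-3-bromo-5,5-diethoxy-2-methylpent-3-enoate (racemic at C2) | COC(=O)C(C)/C(Br)=C/C(OCC)OCC | intermediate
18 | methyl (3Z)-3-[(R)-{(1S,2S,5R,6R)-5-acetoxy-2-[(1R)-1-acetoxy-4-(2-methyl-1,3-dioxolan-2-yl)butyl]-2,6-dimethylcyclohex-3-en-1-yl}(triethylsilyloxy)methyl]-5,5-diethoxy-2-methylpent-3-enoate (epimers at the ester α-carbon, C17) | CC(=O)O[C@@H]1C=C[C@@]([C@H](OC(C)=O)CCC2(C)OCCO2)(C)[C@H]([C@H]1C)[C@@H](O[Si](CC)(CC)CC)/C(=C\C(OCC)OCC)C(C)C(=O)OC | intermediate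
19 | syn-7,8-diol methyl ester from 18 (both hydroxyls anti to the C9 silyloxy group; epimers at C17) | CC(=O)O[C@@H]1C=C[C@@]([C@H](OC(C)=O)CCC2(C)OCCO2)(C)[C@H]([C@H]1C)[C@@H](O[Si](CC)(CC)CC)[C@@](O)([C@@H](O)C(OCC)OCC)C(C)C(=O)OC | intermediate
20 | β-hydroxy-γ-lactone (O7–C19 lactone, 8-OH, 17-methyl, 9-OSiEt3, C6 diethyl acetal, C5 dioxolane; stereocentres as in 23) | CC(=O)O[C@@H]1C=C[C@@]([C@H](OC(C)=O)CCC2(C)OCCO2)(C)[C@H]([C@H]1C)[C@@H](O[Si](CC)(CC)CC)[C@@]1(O)[C@H](C(OCC)OCC)OC(=O)[C@@H]1C | intermediate
21 | keto aldehyde diol (C6 aldehyde, C5 methyl ketone, 8-OH and 9-OH free; stereocentres as in 23) | CC(=O)O[C@@H]1C=C[C@@]([C@H](OC(C)=O)CCC(C)=O)(C)[C@H]([C@H]1C)[C@@H](O)[C@@]1(O)[C@H](C=O)OC(=O)[C@@H]1C | intermediate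
22 | diene (C6 vinyl, C5 isopropenyl; stereocentres as in 23) | CC(=O)O[C@@H]1C=C[C@@]([C@H](OC(C)=O)CCC(C)=C)(C)[C@H]([C@H]1C)[C@@H](O)[C@@]1(O)[C@H](C=C)OC(=O)[C@@H]1C | intermediate
23 | (1S,2R,5Z,7S,8R,9R,10S,11R,12R,17R)-2,12-diacetoxy-8,9-dihydroxybriara-5,13-dien-19,7-olide (CNP0286823.1) | CC(=O)O[C@@H]1C=C[C@@]2(C)[C@H]([C@H]1C)[C@@H](O)[C@@]1(O)[C@H](/C=C(/C)CC[C@H]2OC(C)=O)OC(=O)[C@@H]1C | target

**Count.** Total steps: 15. Longest linear sequence: 12 steps (steps 1, 3–8 and 11–15).

**Steps most likely to fail**

Step 3. The β-substituted Z-acid may add too slowly to the weakly reactive pyrone, the adduct may lose CO2 if the mixture is heated to compensate, and endo selectivity may erode. The fallback sets out from 2 and replaces the acyclic acid by the cyclic, planar cis-enoate furan-2(5H)-one. Cycloaddition at 15 kbar (CH2Cl2, 50 °C) should give the endo tricyclic bis-lactone F1. PhSeNa with 18-crown-6 in THF at 65 °C then opens only the γ-lactone by SN2 attack at its primary O–CH2 carbon, because the O-bearing carbon of the other lactone is a bridgehead, and gives the seleno acid F2. Bu3SnH/AIBN (benzene, 80 °C) turns the CH2SePh group into the C20 methyl and comes back to the route at racemic 5.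

Step 15. Initiation at the allylic, oxygen-flanked vinyl group may be slow and the carbene may oligomerize or isomerize the alkenes before the strained ten-membered ring with a trisubstituted alkene closes. The fallback sets out from 21 and uses relay metathesis. A Wittig reaction of the aldehyde with the ylide from (hex-5-en-1-yl)triphenylphosphonium bromide (NaN(SiMe3)2, THF, −78 °C) gives the relay trienone F3. Methylenation of the ketone (Zn, CH2Br2, TiCl4) gives the relay tetraene F4. The ruthenium carbene then loads at the unhindered terminal alkene, expels cyclopentene to place the metal on C6, and closes onto the isopropenyl group, coming back at 23.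

Step 6. The substrate bias of the ketone next to quaternary C1 may override the catalyst, so that the two enantiomers of 9 are not both reduced to (2R)-carbinols and 10 is obtained in low enantiomeric purity. The fallback sets out from 5 and moves the resolution to the acid. Crystallization with 1-phenylethanamine (whichever enantiomer gives the less soluble salt of the wanted acid) gives the ammonium salt F5, and acidification frees enantiopure 5. This goes through steps 4 and 5 to enantiopure 9, whose reduction now only has to be diastereoselective (the matching oxazaborolidine enantiomer or a bulky achiral hydride), and the route is rejoined at 10.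

**Further compounds**

F1 | step 3 | endo adduct of 2 and furan-2(5H)-one (tricyclic bis-lactone, racemic) | O=C1O[C@@H]2C=C[C@@]1(C)[C@@H]3[C@H]2COC3=O
F2 | step 3 | rac-4-methyl-3-oxo-7-[(phenylselanyl)methyl]-2-oxabicyclo[2.2.2]oct-5-ene-8-carboxylic acid (seleno acid) | O=C1O[C@@H]2C=C[C@@]1(C)[C@H]([C@H]2C[Se]c1ccccc1)C(=O)O
F3 | step 15 | relay trienone (21 with the C6 aldehyde converted into a (Z)-hepta-1,6-dienyl group) | CC(=O)O[C@@H]1C=C[C@@]([C@H](OC(C)=O)CCC(C)=O)(C)[C@H]([C@H]1C)[C@@H](O)[C@@]1(O)[C@H](/C=C\CCCC=C)OC(=O)[C@@H]1C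
F4 | step 15 | relay tetraene (F3 with the C5 ketone methylenated) | CC(=O)O[C@@H]1C=C[C@@]([C@H](OC(C)=O)CCC(C)=C)(C)[C@H]([C@H]1C)[C@@H](O)[C@@]1(O)[C@H](/C=C\CCCC=C)OC(=O)[C@@H]1C
F5 | step 6 | 1-phenylethanaminium salt of the (1R,4S,7R,8S)-acid 5 (hand of the amine not drawn) | O=C1O[C@@H]2C=C[C@@]1(C)[C@H]([C@H]2C)C(=O)[O-].CC([NH3+])c1ccccc1
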